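**Plan**

1. Locants used below: decalin carbons C1–C10, with C4 = CMe2, C5=C6 the alkene, C7 = CH2, C8 = CHMe, C9 the quaternary carbon and C10 the ring-fusion CH; ring A = C1–C5/C10, ring B = C5–C10.
2. Retrosynthetic cuts, in order: aryl O–SO3H and aryl–CHO; the C7–S helper bond and C8–CH3; C9–CH3 and C9–CH2Ar; then C5–C10 and C7–C8 together; last the two olefination bonds (C9=C10, C6=C7) and C3–C4.
3. Enabling feature: both ring-B bonds flank the only alkene, so C5–C6–C7 is an allyl triad (a sulfonyl allyl anion reacting gamma, then alpha) and C10–C9–C8 maps onto the beta-, alpha- and acyl carbons of an enoate.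
4. Forward order: acyclic allyl sulfone/enoate → rings A and B in one anionic (3+3) annulation → C9 arylmethyl, then C9 methyl → C8 methyl → desulfonylation → formylation, deprotection, sulfation.
5. Stereochemistry: C10 from the 8-phenylmenthyl ester in the Michael event; C9 by methylation anti to the pseudo-axial H-10; C8 by axial methyl addition anti to the axial C9 methyl group.
6. Helpers, all removed: PhSO2 at C7, the C8 carbonyl left by the ester, MOM ethers, a transient catechol boronate.

Key step: step 7

Assumption: the lithiated allyl sulfone adds to the 8-phenylmenthyl enoate with facial control of the kind known for organocopper additions to 8-phenylmenthyl crotonates (pi-stacked s-trans enoate), and the alcohol 10 is defined as the antipode that gives (10S)-15; the target is obtained as the free hydrogen sulfate after an acidic ion-exchange resin.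

**Route**

Step 1
Reactants: 1 2-(3-chloropropyl)-1,3-dioxolane; 2 ethyl 3-methylbut-2-enoate
Product: 4 ethyl 6-(1,3-dioxolan-2-yl)-3,3-dimethylhexanoate, via Grignard reagent 3 (not isolated)
Conditions: Mg, THF, reflux; then 2, CuI (10 mol %), Me3SiCl, THF, −40 to 0 °C; aq NH4Cl
Reagents that add atoms: none
Why: Copper-catalysed, Me3SiCl-accelerated conjugate addition of the Grignard reagent to the beta,beta-disubstituted enoate should build the gem-dimethyl carbon C4 without creating a stereocentre.

Step 2
Reactants: 4 ethyl 6-(1,3-dioxolan-2-yl)-3,3-dimethylhexanoate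
Product: 5 6-(1,3-dioxolan-2-yl)-3,3-dimethylhexanal
Conditions: i-Bu2AlH (1.05 equiv), CH2Cl2, −78 °C; Rochelle salt
Reagents that add atoms: none
Why: Partial reduction of the ester with i-Bu2AlH at low temperature should stop at the aldehyde through the stable aluminium hemiacetal, and the dioxolane is inert.

Step 3
Reactants: 5 6-(1,3-dioxolan-2-yl)-3,3-dimethylhexanal; 6 diethyl [(phenylsulfonyl)methyl]phosphonate
Product: 8 2-[(5E)-4,4-dimethyl-7-(phenylsulfonyl)hept-5-en-1-yl]-1,3-dioxolane, via vinyl sulfone 7 (not isolated)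
Conditions: NaH, THF, 0 °C to rt; then KOt-Bu (0.2 equiv), rt
Reagents that add atoms: none
Why: Horner–Wadsworth–Emmons olefination gives the (E)-vinyl sulfone, and base-mediated 1,3-proton shift (vinyl-to-allyl sulfone isomerisation) should then move the alkene to the more stable gamma-alkylated position, leaving the acidic CH2 next to sulfur.

Step 4
Reactants: 8 2-[(5E)-4,4-dimethyl-7-(phenylsulfonyl)hept-5-en-1-yl]-1,3-dioxolane
Product: 9 (6E)-5,5-dimethyl-8-(phenylsulfonyl)oct-6-enal
Conditions: 1 M HCl (aq), THF, rt
Reagents that add atoms: water, O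
Why: Acid-catalysed acetal hydrolysis should free the aldehyde while the allyl sulfone and the isolated alkene are stable to dilute acid.

Step 5
Reactants: 10 8-phenylmenthol, 5-methyl-2-(2-phenylpropan-2-yl)cyclohexan-1-ol (the antipode that gives the drawn C10 configuration in step 7); 11 triethyl phosphonoacetate
Product: 12 8-phenylmenthyl (diethoxyphosphoryl)acetate
Conditions: DMAP (0.3 equiv), toluene, reflux with removal of ethanol
Reagents that add atoms: none
Why: DMAP-catalysed transesterification, driven by distilling out ethanol, should attach the chiral alkoxy group to the phosphonoacetate.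

Step 6
Reactants: 9 (6E)-5,5-dimethyl-8-(phenylsulfonyl)oct-6-enal; 12 8-phenylmenthyl (diethoxyphosphoryl)acetate
Product: 13 8-phenylmenthyl (2E,8E)-7,7-dimethyl-10-(phenylsulfonyl)deca-2,8-dienoate
Conditions: LiCl, i-Pr2NEt, MeCN, rt
Reagents that add atoms: none
Why: Horner–Wadsworth–Emmons olefination under Masamune–Roush conditions should give the (E)-enoate with a base too weak to deprotonate the allyl sulfone.

Step 7
Reactants: 13 8-phenylmenthyl (2E,8E)-7,7-dimethyl-10-(phenylsulfonyl)deca-2,8-dienoate
Product: 15 (10S)-4,4-dimethyl-7-(phenylsulfonyl)octal-5-en-8-one (route locants; C7 epimers), via Michael adduct 14 (not isolated)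
Conditions: LiN(SiMe3)2 (1.1 equiv), THF (0.01 M), −78 °C, then 0 °C to rt; aq NH4Cl
Reagents that add atoms: none
Why: Proposed new method: LiN(SiMe3)2 removes the most acidic proton (CH2 next to sulfur, C7) and the sulfonyl allyl anion adds through its gamma-terminus C5 to the enoate beta-carbon C10 (Michael addition, 6-exo-trig, ring A); HN(SiMe3)2 then relays a proton from C5 to the ester enolate, and the regenerated allyl anion acylates through its alpha-terminus C7 at the ester carbon C8 (Dieckmann-type closure, 6-exo-trig, ring B) with loss of the 8-phenylmenthoxide, ending as the stabilised beta-keto sulfone enolate. The closest known reaction types are the Hauser–Kraus and other Michael–Dieckmann annulations of sulfonyl carbanions and the gamma-selective conjugate addition of lithiated allyl sulfones; their union in one bicyclising (3+3) event with a chiral alkoxide as leaving group is the new element. The one lasting stereocentre, C10, is set in the Michael event by the auxiliary, whose phenyl ring stacks over one face of the s-trans enoate so that C5 enters from the open face; C5 becomes trigonal again and C7 is epimerisable and is removed later. The step needs gamma-attack in the first event and alpha-attack in the second, and both follow from ring size (six-membered against eight- and four-membered alternatives), helped by the gem-dimethyl group (Thorpe–Ingold effect). Chemoselective deprotonation is secured by the acidity order allyl sulfone CH2 > enoate gamma-CH2, and every stage is downhill (sulfonyl anion, ester enolate, sulfonyl allyl anion, beta-keto sulfone enolate), so one equivalent of base suffices.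

Step 8
Reactants: 16 2,4,5-trihydroxybenzaldehyde
Product: 17 2,4,5-tris(methoxymethoxy)benzaldehyde
Conditions: MeOCH2Cl (3.6 equiv), i-Pr2NEt, CH2Cl2, 0 °C to rt
Reagents that add atoms: chloromethyl methyl ether, COCCl
Why: Williamson-type O-alkylation should protect all three phenols as MOM ethers, which tolerate the strong bases ahead and later direct the ortho-lithiation.

Step 9
Reactants: 17 2,4,5-tris(methoxymethoxy)benzaldehyde
Product: 18 [2,4,5-tris(methoxymethoxy)phenyl]methanol
Conditions: NaBH4, MeOH, 0 °C
Reagents that add atoms: none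
Why: Borohydride reduction of the aryl aldehyde should give the benzylic alcohol.

Step 10
Reactants: 18 [2,4,5-tris(methoxymethoxy)phenyl]methanol
Product: 19 1-(chloromethyl)-2,4,5-tris(methoxymethoxy)benzene
Conditions: PPh3, N-chlorosuccinimide, CH2Cl2, 0 °C; used at once
Reagents that add atoms: N-chlorosuccinimide, O=C1CCC(=O)N1Cl
Why: Appel-type chlorination under neutral conditions should give the benzylic chloride without loss of the acid-labile MOM ethers.

Step 11
Reactants: 15 (10S)-4,4-dimethyl-7-(phenylsulfonyl)octal-5-en-8-one; 19 1-(chloromethyl)-2,4,5-tris(methoxymethoxy)benzene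
Product: 20 (10S)-4,4-dimethyl-7-(phenylsulfonyl)-9-[2,4,5-tris(methoxymethoxy)benzyl]octal-5-en-8-one (route locants; C7 and C9 epimers)
Conditions: LiN(i-Pr)2 (2.2 equiv), THF–DMPU, −78 to −20 °C; 19, Bu4NI (cat.), −78 to 0 °C; aq NH4Cl
Reagents that add atoms: none
Why: Alkylation of the beta-keto sulfone dianion should occur at its more basic C9 enolate carbon (gamma-alkylation of a 1,3-dicarbonyl-type dianion), and the C9 configuration is irrelevant because this centre is enolised again in step 12.

Step 12
Reactants: 20 (10S)-4,4-dimethyl-7-(phenylsulfonyl)-9-[2,4,5-tris(methoxymethoxy)benzyl]octal-5-en-8-one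
Product: 21 the C9-methylated ketone, 4,4,9-trimethyl-7-(phenylsulfonyl)-9-[2,4,5-tris(methoxymethoxy)benzyl]octal-5-en-8-one with C9 methyl trans to H-10 and arylmethyl cis to H-10 (C7 epimers)
Conditions: LiN(i-Pr)2 (2.2 equiv), THF–DMPU, −78 to −30 °C; MeI (1.05 equiv), −78 °C; aq NH4Cl
Reagents that add atoms: iodomethane, CI
Why: A second dianion alkylation should create the quaternary centre, the small electrophile entering anti to the pseudo-axial ring-fusion hydrogen at C10 (axial alkylation of a cyclohexanone-type enolate), so that the methyl group ends trans and the arylmethyl group cis to H-10.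

Step 13
Reactants: 21 the C9-methylated ketone
Product: 22 the corresponding C8 alcohol, a beta-hydroxy sulfone (C7 and C8 epimers)
Conditions: NaBH4, MeOH–THF, 0 °C to rt
Reagents that add atoms: none
Why: Borohydride reduction of the beta-keto sulfone should give the beta-hydroxy sulfone, whose two new centres are erased in step 14.

Step 14
Reactants: 22 the C8 alcohol
Product: 24 the 7-(phenylsulfonyl)octa-5,7-diene (C5=C6 and C7=C8; C9 and C10 as in 21), via mesylate 23 (not isolated)
Conditions: MeSO2Cl, Et3N, CH2Cl2, 0 °C; then DBU, rt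
Reagents that add atoms: none
Why: Mesylation followed by E1cB elimination through the acidic proton next to sulfur (dehydration of a beta-hydroxy sulfone) should give the 2-sulfonyl-1,3-diene.

Step 15
Reactants: 24 the 7-(phenylsulfonyl)octa-5,7-diene
Product: 25 the C8-methylated allyl sulfone, C8 methyl cis to the C9 arylmethyl group and to H-10, alkene at C5=C6 (C7 epimers)
Conditions: MeLi (1.2 equiv), THF, −78 °C; aq NH4Cl at −78 °C
Reagents that add atoms: methyllithium, [Li]C
Why: Conjugate addition of methyllithium to the vinyl sulfone should deliver the methyl group to C8 by antiparallel (axial) attack on the face opposite the pseudo-axial C9 methyl group, and kinetic protonation of the sulfonyl allyl anion at C7 returns the C5=C6 alkene.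

Step 16
Reactants: 25 the C8-methylated allyl sulfone
Product: 26 1-{[(1R,2R,8aS)-1,2,5,5-tetramethyl-1,2,3,5,6,7,8,8a-octahydronaphthalen-1-yl]methyl}-2,4,5-tris(methoxymethoxy)benzene
Conditions: PdCl2(dppp) (5 mol %), LiBHEt3 (2 equiv), THF, 0 °C to rt
Reagents that add atoms: none
Why: Palladium-catalysed reductive desulfonylation of the allylic sulfone should transfer hydride to the less substituted allyl terminus C7 and so keep the trisubstituted C5=C6 alkene.

Step 17
Reactants: 26 the tris-MOM arene of step 16
Product: 28 2,5,6-tris(methoxymethoxy)-3-{[(1R,2R,8aS)-1,2,5,5-tetramethyl-1,2,3,5,6,7,8,8a-octahydronaphthalen-1-yl]methyl}benzaldehyde, via aryllithium 27 (not isolated)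
Conditions: n-BuLi, TMEDA, THF, −78 to −20 °C; DMF, −78 °C to rt; aq NH4Cl
Reagents that add atoms: N,N-dimethylformamide, CN(C)C=O
Why: Directed ortho-metalation at the ring position flanked by two MOM ethers and trapping with DMF (formylation) should place the aldehyde between the two oxygens.

Step 18
Reactants: 28 the tris-MOM aldehyde
Product: 29 2,3,6-trihydroxy-5-{[(1R,2R,8aS)-1,2,5,5-tetramethyl-1,2,3,5,6,7,8,8a-octahydronaphthalen-1-yl]methyl}benzaldehyde
Conditions: 2 M HCl (aq), THF–i-PrOH, 35 °C, argon
Reagents that add atoms: none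
Why: Mild acid hydrolysis of the three MOM acetals should free the triol without touching the trisubstituted alkene.

Step 19
Reactants: 29 the triol aldehyde
Product: 31 2-formyl-3,4-dihydroxy-6-{[(1R,2R,8aS)-1,2,5,5-tetramethyl-1,2,3,5,6,7,8,8a-octahydronaphthalen-1-yl]methyl}phenyl hydrogen sulfate, via cyclic phenylboronate 30 (not isolated)
Conditions: PhB(OH)2 (1.05 equiv), toluene, 4 Å molecular sieves, 60 °C; then SO3·pyridine, pyridine–DMF, 40 °C; H2O; Dowex 50W (H+ form), 0 °C
Reagents that add atoms: sulfur trioxide–pyridine complex, O=S(=O)([O-])[n+]1ccccc1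
Why: Masking the catechol in the flask as its cyclic boronate should leave only the phenol next to the arylmethyl group open to O-sulfonation by SO3·pyridine, and aqueous work-up hydrolyses the boronate.

**Compound list**

1 | 2-(3-chloropropyl)-1,3-dioxolane | ClCCCC1OCCO1 | starting material
2 | ethyl 3-methylbut-2-enoate | CCOC(=O)C=C(C)C | starting material
3 | [3-(1,3-dioxolan-2-yl)propyl]magnesium chloride | Cl[Mg]CCCC1OCCO1 | intermediate (not isolated)
4 | ethyl 6-(1,3-dioxolan-2-yl)-3,3-dimethylhexanoate | CCOC(=O)CC(C)(C)CCCC1OCCO1 | intermediate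
5 | 6-(1,3-dioxolan-2-yl)-3,3-dimethylhexanal | O=CCC(C)(C)CCCC1OCCO1 | intermediate
6 | diethyl [(phenylsulfonyl)methyl]phosphonate | CCOP(=O)(CS(=O)(=O)c1ccccc1)OCC | starting material
7 | 2-[(6E)-4,4-dimethyl-7-(phenylsulfonyl)hept-6-en-1-yl]-1,3-dioxolane | O=S(=O)(/C=C/CC(C)(C)CCCC1OCCO1)c1ccccc1 | intermediate (not isolated)
8 | 2-[(5E)-4,4-dimethyl-7-(phenylsulfonyl)hept-5-en-1-yl]-1,3-dioxolane | O=S(=O)(C/C=C/C(C)(C)CCCC1OCCO1)c1ccccc1 | intermediate
9 | (6E)-5,5-dimethyl-8-(phenylsulfonyl)oct-6-enal | O=CCCCC(C)(C)/C=C/CS(=O)(=O)c1ccccc1 | intermediate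
10 | 8-phenylmenthol, 5-methyl-2-(2-phenylpropan-2-yl)cyclohexan-1-ol (one enantiomer; configuration of the auxiliary not encoded in the SMILES of 10 and 12–14) | CC1CCC(C(C1)O)C(C)(C)c2ccccc2 | starting material
11 | triethyl phosphonoacetate | CCOC(=O)CP(=O)(OCC)OCC | starting material
12 | 8-phenylmenthyl (diethoxyphosphoryl)acetate | CC1CCC(C(C1)OC(=O)CP(=O)(OCC)OCC)C(C)(C)c2ccccc2 | intermediate
13 | 8-phenylmenthyl (2E,8E)-7,7-dimethyl-10-(phenylsulfonyl)deca-2,8-dienoate | CC1CCC(C(C1)OC(=O)/C=C/CCCC(C)(C)/C=C/CS(=O)(=O)c2ccccc2)C(C)(C)c3ccccc3 | intermediate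
14 | 8-phenylmenthyl 2-{(1S,2R)-3,3-dimethyl-2-[(E)-2-(phenylsulfonyl)ethenyl]cyclohexyl}acetate (trans shown; the vinyl-bearing centre is lost in the next event) | CC1CCC(C(C1)OC(=O)C[C@@H]2CCCC(C)(C)[C@H]2/C=C/S(=O)(=O)c3ccccc3)C(C)(C)c4ccccc4 | intermediate (not isolated)
15 | (8aS)-5,5-dimethyl-3-(phenylsulfonyl)-1,5,6,7,8,8a-hexahydronaphthalen-2(3H)-one (10S in route locants; C7 epimers) | O=C1C(S(=O)(=O)c2ccccc2)C=C3[C@@H](CCCC3(C)C)C1 | intermediate
16 | 2,4,5-trihydroxybenzaldehyde | O=Cc1cc(O)c(O)cc1O | starting material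
17 | 2,4,5-tris(methoxymethoxy)benzaldehyde | O=Cc1cc(OCOC)c(OCOC)cc1OCOC | intermediate
18 | [2,4,5-tris(methoxymethoxy)phenyl]methanol | OCc1cc(OCOC)c(OCOC)cc1OCOC | intermediate
19 | 1-(chloromethyl)-2,4,5-tris(methoxymethoxy)benzene | ClCc1cc(OCOC)c(OCOC)cc1OCOC | intermediate
20 | 15 carrying a 2,4,5-tris(methoxymethoxy)benzyl group on C9 (C7 and C9 epimers; C10 as in 15) | O=C1C(S(=O)(=O)c2ccccc2)C=C3[C@@H](CCCC3(C)C)C1Cc4cc(OCOC)c(OCOC)cc4OCOC | intermediate
21 | C9-quaternary beta-keto sulfone: C9 methyl trans to H-10, C9 arylmethyl cis to H-10 (C7 epimers) | O=C1C(S(=O)(=O)c2ccccc2)C=C3[C@@H](CCCC3(C)C)[C@]1(C)Cc4cc(OCOC)c(OCOC)cc4OCOC | intermediate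
22 | C8 alcohol of 21 (beta-hydroxy sulfone; C7 and C8 epimers) | OC1C(S(=O)(=O)c2ccccc2)C=C3[C@@H](CCCC3(C)C)[C@]1(C)Cc4cc(OCOC)c(OCOC)cc4OCOC | intermediate
23 | C8 methanesulfonate of 22 | CS(=O)(=O)OC1C(S(=O)(=O)c2ccccc2)C=C3[C@@H](CCCC3(C)C)[C@]1(C)Cc4cc(OCOC)c(OCOC)cc4OCOC | intermediate (not isolated)
24 | 2-sulfonyl-1,3-diene: C5=C6 and C7=C8, PhSO2 on C7, C9 and C10 as in 21 | C1=C(S(=O)(=O)c2ccccc2)C=C3[C@@H](CCCC3(C)C)[C@]1(C)Cc4cc(OCOC)c(OCOC)cc4OCOC | intermediate
25 | allyl sulfone: C8 methyl cis to the C9 arylmethyl group and H-10, C5=C6 alkene, PhSO2 on C7 (C7 epimers) | C[C@@H]1C(S(=O)(=O)c2ccccc2)C=C3[C@@H](CCCC3(C)C)[C@]1(C)Cc4cc(OCOC)c(OCOC)cc4OCOC | intermediate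
26 | 1-{[(1R,2R,8aS)-1,2,5,5-tetramethyl-1,2,3,5,6,7,8,8a-octahydronaphthalen-1-yl]methyl}-2,4,5-tris(methoxymethoxy)benzene | C[C@@H]1CC=C2[C@@H](CCCC2(C)C)[C@]1(C)Cc3cc(OCOC)c(OCOC)cc3OCOC | intermediate
27 | aryllithium of 26, lithium on the ring carbon between two MOM ethers | C[C@@H]1CC=C2[C@@H](CCCC2(C)C)[C@]1(C)Cc3cc(OCOC)c(OCOC)c([Li])c3OCOC | intermediate (not isolated)
28 | 2,5,6-tris(methoxymethoxy)-3-{[(1R,2R,8aS)-1,2,5,5-tetramethyl-1,2,3,5,6,7,8,8a-octahydronaphthalen-1-yl]methyl}benzaldehyde | C[C@@H]1CC=C2[C@@H](CCCC2(C)C)[C@]1(C)Cc3cc(OCOC)c(OCOC)c(C=O)c3OCOC | intermediate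
29 | 2,3,6-trihydroxy-5-{[(1R,2R,8aS)-1,2,5,5-tetramethyl-1,2,3,5,6,7,8,8a-octahydronaphthalen-1-yl]methyl}benzaldehyde | C[C@@H]1CC=C2[C@@H](CCCC2(C)C)[C@]1(C)Cc3cc(O)c(O)c(C=O)c3O | intermediate
30 | cyclic phenylboronate of the catechol of 29 | C[C@@H]1CC=C2[C@@H](CCCC2(C)C)[C@]1(C)Cc3cc4OB(c5ccccc5)Oc4c(C=O)c3O | intermediate (not isolated)
31 | 2-formyl-3,4-dihydroxy-6-{[(1R,2R,8aS)-1,2,5,5-tetramethyl-1,2,3,5,6,7,8,8a-octahydronaphthalen-1-yl]methyl}phenyl hydrogen sulfate (8R,9R,10S in route locants) | C[C@@H]1CC=C2[C@@H](CCCC2(C)C)[C@]1(C)Cc3cc(O)c(O)c(C=O)c3OS(=O)(=O)O | target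

**Summary**

Total step count: 19. Longest linear sequence: 15 steps (steps 1–4, 6, 7 and 11–19).

Steps most likely to fail:

1. Step 7 (Proposed new method). The hindered gamma-terminus may add too slowly, so that intermolecular addition competes. The proton relay or the acylation of the hindered ester may stall after the first ring. Facial selectivity in the Michael event may be low. Fallback, from 13 back to 15: the Michael event alone is run at −78 °C and quenched with acetic acid, so that the adduct 14 is isolated and freed from its diastereomer while the auxiliary is still attached. Ti(OEt)4 in boiling ethanol then exchanges the hindered alkoxy group to give ethyl 2-{(1S,2R)-3,3-dimethyl-2-[(E)-2-(phenylsulfonyl)ethenyl]cyclohexyl}acetate F1. KN(SiMe3)2 in THF closes ring B by the known intramolecular acylation of a sulfonyl carbanion (sulfone Dieckmann condensation) to give 15.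

2. Step 12. Incomplete dianion formation would divert methylation to C7 or oxygen, and the facial preference of the C9 enolate may be low or opposite to that assumed. Fallback, from 15 back to 21: the order of the two alkylations is reversed. The dianion of 15 is first methylated to the 9-methyl beta-keto sulfone F2, and its dianion is then alkylated with 19. The two orders give opposite C9 epimers, so whichever face the enolate prefers, one order should deliver 21.

3. Step 19. The catechol may be masked incompletely, leading to over-sulfation; the electron-rich triol may oxidise in air; the sulfate may be lost on the acidic resin. Fallback, from 29 back to 31: (t-Bu)2Si(OSO2CF3)2 and 2,6-lutidine in DMF convert the catechol into the isolable cyclic di-tert-butylsilylene of 29 F3. SO3·NMe3 with Et3N in DMF at 50 °C sulfates the remaining phenol to give the aryl hydrogen sulfate of the silylene F4. HF·pyridine in THF removes the silylene to give 31.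

Further compounds
F1 | step 7 | ethyl 2-{(1S,2R)-3,3-dimethyl-2-[(E)-2-(phenylsulfonyl)ethenyl]cyclohexyl}acetate | CCOC(=O)C[C@@H]1CCCC(C)(C)[C@H]1/C=C/S(=O)(=O)c2ccccc2
F2 | step 12 | 9-methyl beta-keto sulfone, (8aS)-1,5,5-trimethyl-3-(phenylsulfonyl)-1,5,6,7,8,8a-hexahydronaphthalen-2(3H)-one (C7 and C9 epimers) | O=C1C(S(=O)(=O)c2ccccc2)C=C3[C@@H](CCCC3(C)C)C1C
F3 | step 19 | cyclic di-tert-butylsilylene of the catechol of 29 | C[C@@H]1CC=C2[C@@H](CCCC2(C)C)[C@]1(C)Cc3cc4O[Si](C(C)(C)C)(C(C)(C)C)Oc4c(C=O)c3O
F4 | step 19 | aryl hydrogen sulfate of the silylene F3 | C[C@@H]1CC=C2[C@@H](CCCC2(C)C)[C@]1(C)Cc3cc4O[Si](C(C)(C)C)(C(C)(C)C)Oc4c(C=O)c3OS(=O)(=O)O
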